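**Plan**
- Retrosynthetic cuts, in order: the O15 silyl ether; the 7α‑OH traced back to a 9α‑OH by allylic 1,3‑transposition; the C6–O and C9–O bonds to O2 added across a 6,8‑diene; C5–H and the C1–C2 single bond to a 1,5,8‑trien‑7‑one; the C1–C10 bond (key step); then C1=C2 (Wittig), C12–C13 (B‑alkyl Suzuki), C9–C11 (Stille), C7–O (borylation/oxidation) and C3–C4 (cation capture) on a benzene ring.
- Enabling feature: ring B (C5–C10) carries its C7 oxygen para to the quaternary C10 and has sp2 carbons at C8 (methyl C17) and C9 (side chain). That is the pattern of a 4,4‑disubstituted cyclohexa‑2,5‑dienone, and so of a para‑methyl phenol C‑alkenylated at C10 by C1 of a chain hung on C5.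
- Forward order: ring B is bought as an arene and dressed to a pentasubstituted phenol, the C11–C15 chain is joined by Suzuki coupling, ring A (C1–C5, C10) is closed by palladium‑catalysed dearomatisation, and ring B is then adjusted in oxidation level.
- Stereochemistry: C10 from the chiral phosphine on palladium; C5 from Li/NH3 protonation trans to the C10 methyl; 9α‑O from α‑face singlet‑oxygen addition; 6β‑O from α‑face hydride; 7α‑O from the suprafacial 1,3‑shift of the 9α oxygen; 13Z from trans‑hydroalumination/iodination.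

Key step: step 12

Assumption: the ligand enantiomer in step 12 that gives the 10β‑methyl dienone is chosen by a pilot run. The phenol is carried unprotected from 7 on, with one extra equivalent of reagent wherever the O–H consumes it.

**Route**

Step 1
Reactants: 1 2-bromo-1,3-dimethylbenzene
Product: 2 1-(3-bromo-2,4-dimethylphenyl)ethan-1-one
Conditions: AcCl (1.1 equiv), AlCl3 (1.2 equiv), CH2Cl2, 0 °C to rt
Reagents that add atoms: acetyl chloride, CC(=O)Cl
Why: Friedel–Crafts acylation should go to the position that is ortho to one methyl and para to the other (meta to bromine), as in the acetylation of m-xylene.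

Step 2
Reactants: 2 1-(3-bromo-2,4-dimethylphenyl)ethan-1-one
Product: 3 2-(3-bromo-2,4-dimethylphenyl)propan-2-ol
Conditions: MeMgBr (1.5 equiv), THF, 0 °C to rt; aq NH4Cl
Reagents that add atoms: methylmagnesium bromide, C[Mg]Br
Why: Grignard addition to the aryl methyl ketone gives the tertiary benzylic alcohol whose carbinol carbon becomes C4 with both of its methyl groups.

Step 3
Reactants: 3 2-(3-bromo-2,4-dimethylphenyl)propan-2-ol
Product: 4 methyl 3-(3-bromo-2,4-dimethylphenyl)-3-methylbutanoate
Conditions: 1-(tert-butyldimethylsilyloxy)-1-methoxyethene (2 equiv), Bi(OTf)3 (5 mol %), CH2Cl2, 0 °C to rt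
Reagents that add atoms: 1-(tert-butyldimethylsilyloxy)-1-methoxyethene, C=C(OC)O[Si](C)(C)C(C)(C)C
Why: Lewis-acid ionisation of the tertiary benzylic alcohol and capture of the cumyl-type cation by the ketene silyl acetal (SN1 alkylation of a silyl enolate, the catalytic form of the Reetz tert-alkylation) builds quaternary C4 with C3 and C2 attached.

Step 4
Reactants: 4 methyl 3-(3-bromo-2,4-dimethylphenyl)-3-methylbutanoate
Product: 5 methyl 3-(3-bromo-5-iodo-2,4-dimethylphenyl)-3-methylbutanoate
Conditions: N-iodosuccinimide (1.1 equiv), CF3CO2H (0.3 equiv), MeCN, rt to 40 °C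
Reagents that add atoms: N-iodosuccinimide, O=C1CCC(=O)N1I
Why: Electrophilic aromatic iodination should take the one free position that is ortho and para to the two ring methyl groups, since the other is meta to both and crowded by the tert-alkyl group.

Step 5
Reactants: 5 methyl 3-(3-bromo-5-iodo-2,4-dimethylphenyl)-3-methylbutanoate
Product: 7 methyl 3-(3-bromo-5-hydroxy-2,4-dimethylphenyl)-3-methylbutanoate, via arylboronic pinacol ester 6 (not isolated)
Conditions: B2pin2 (1.2 equiv), PdCl2(dppf) (3 mol %), KOAc (3 equiv), dioxane, 80 °C; then 30% aq H2O2, aq NaHCO3, THF, 0 °C to rt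
Reagents that add atoms: hydrogen peroxide, OO
Why: Miyaura borylation is selective for the aryl iodide over the bromide flanked by two methyl groups, and peroxide oxidation of the boronate (aryl shift from boron to oxygen) gives the phenol whose oxygen becomes O7.

Step 6
Reactants: 7 methyl 3-(3-bromo-5-hydroxy-2,4-dimethylphenyl)-3-methylbutanoate
Product: 8 methyl 3-(3-ethenyl-5-hydroxy-2,4-dimethylphenyl)-3-methylbutanoate
Conditions: tributyl(vinyl)stannane (1.3 equiv), Pd(P(t-Bu)3)2 (3 mol %), CsF (2.2 equiv), dioxane, 100 °C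
Reagents that add atoms: tributyl(vinyl)stannane, C=C[Sn](CCCC)(CCCC)CCCC
Why: Stille coupling with a bulky electron-rich phosphine is an established answer to di-ortho-substituted aryl bromides, tolerates the phenol and the ester, and installs C11 and C12 as a vinyl group.

Step 7
Reactants: 9 but-2-yn-1-ol
Product: 11 (Z)-3-iodobut-2-en-1-ol, via alkenylaluminate 10 (not isolated)
Conditions: NaAlH2(OCH2CH2OMe)2 (1.5 equiv), THF, 0 °C to rt; then I2 (1.6 equiv), THF, −78 °C to 0 °C
Reagents that add atoms: iodine, II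
Why: Alkoxide-directed trans-hydroalumination of the propargylic alcohol places aluminium on C3 in a five-membered ring and iodinolysis goes with retention, which fixes the geometry that becomes the 13Z alkene.

Step 8
Reactants: 11 (Z)-3-iodobut-2-en-1-ol
Product: 12 tert-butyl{[(Z)-3-iodobut-2-en-1-yl]oxy}dimethylsilane
Conditions: TBSCl (1.2 equiv), imidazole (2 equiv), CH2Cl2, 0 °C to rt
Reagents that add atoms: tert-butyldimethylsilyl chloride, CC(C)(C)[Si](C)(C)Cl
Why: Standard silylation of a primary alcohol masks O15 until the last step.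

Step 9
Reactants: 8 methyl 3-(3-ethenyl-5-hydroxy-2,4-dimethylphenyl)-3-methylbutanoate; 12 tert-butyl{[(Z)-3-iodobut-2-en-1-yl]oxy}dimethylsilane
Product: 14 methyl 3-{3-[(Z)-5-(tert-butyldimethylsilyloxy)-3-methylpent-3-en-1-yl]-5-hydroxy-2,4-dimethylphenyl}-3-methylbutanoate, via bis-boryl intermediate 13 (not isolated)
Conditions: 8, 9-BBN (2.3 equiv), THF, rt to 50 °C; then 12 (1.1 equiv), PdCl2(dppf) (5 mol %), 3 M aq K3PO4 (3 equiv), DMF, rt to 45 °C
Reagents that add atoms: none
Why: Anti-Markovnikov hydroboration of the styrene (one further equivalent of borane is taken up by the phenol O–H and released again by the aqueous base) followed by B-alkyl Suzuki–Miyaura coupling with the alkenyl iodide joins C12 to C13 with retention of the Z geometry.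

Step 10
Reactants: 14 methyl 3-{3-[(Z)-5-(tert-butyldimethylsilyloxy)-3-methylpent-3-en-1-yl]-5-hydroxy-2,4-dimethylphenyl}-3-methylbutanoate
Product: 15 3-{3-[(Z)-5-(tert-butyldimethylsilyloxy)-3-methylpent-3-en-1-yl]-5-hydroxy-2,4-dimethylphenyl}-3-methylbutanal
Conditions: i-Bu2AlH (2.3 equiv), CH2Cl2, −78 °C; aq potassium sodium tartrate
Reagents that add atoms: none
Why: Partial reduction of a methyl ester with diisobutylaluminium hydride at low temperature should stop at the aluminium hemiacetal, helped here by the neopentyl-type surroundings, after the first equivalent has deprotonated the phenol.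

Step 11
Reactants: 15 3-{3-[(Z)-5-(tert-butyldimethylsilyloxy)-3-methylpent-3-en-1-yl]-5-hydroxy-2,4-dimethylphenyl}-3-methylbutanal
Product: 16 5-[(Z)-5-bromo-2-methylpent-4-en-2-yl]-3-[(Z)-5-(tert-butyldimethylsilyloxy)-3-methylpent-3-en-1-yl]-2,4-dimethylphenol
Conditions: [Ph3PCH2Br]Br (3.0 equiv), KOtBu (4.0 equiv), THF, −78 °C; then 15, −78 °C to −20 °C
Reagents that add atoms: (bromomethyl)triphenylphosphonium bromide, [Br-].BrC[P+](c1ccccc1)(c1ccccc1)c1ccccc1
Why: Wittig olefination with the non-stabilised bromomethylene ylide at low temperature should give mainly the Z-bromoalkene (the usual halomethylenation route to Z-alkenyl halides), with the extra base carrying the phenol as its potassium salt and the minor E isomer removed by chromatography.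

Step 12
Reactants: 16 5-[(Z)-5-bromo-2-methylpent-4-en-2-yl]-3-[(Z)-5-(tert-butyldimethylsilyloxy)-3-methylpent-3-en-1-yl]-2,4-dimethylphenol
Product: 17 15-(tert-butyldimethylsilyloxy)labda-1,5,8,13(Z)-tetraen-7-one (10β-methyl)
Conditions: Pd2(dba)3 (2.5 mol %), AntPhos [4-(anthracen-9-yl)-3-tert-butyl-2,3-dihydrobenzo[d][1,3]oxaphosphole] (6 mol %, enantiomer giving the 10β-methyl product), K2CO3 (2.0 equiv), toluene, 100 °C
Reagents that add atoms: none
Why: Proposed new method: zerovalent palladium inserts into the C1–Br bond with retention of the Z geometry, the phenoxide formed by K2CO3 replaces bromide on divalent palladium and binds through its para carbon C10, and reductive elimination forms C1–C10 and releases the cross-conjugated dienone; the closest known reaction type is the palladium-catalysed enantioselective dearomative cyclisation of para-substituted phenols onto tethered aryl bromides, which gives ring-fusion quaternary carbons with this catalyst system, and an alkenyl bromide should add oxidatively at least as easily as an aryl bromide. Ring A closes as a six-membered carbocycle by C–C reductive elimination from a seven-membered palladacycle that holds C1 and C10. C10, the only new stereocentre, is set by the P-chiral monophosphine on palladium, which selects one face of the prochiral phenoxide carbon in the bond-forming step. The step needs attack at the para carbon C10 and not at the ortho carbon C6, which is equally within reach of a six-membered ring and would lead back to an aromatic product: the substrate secures this because closure at C6 requires a rotamer about C5–C4 in which a C4 methyl eclipses the C10 methyl (allylic 1,3-strain), whereas the preferred rotamer already holds the alkenyl chain over C10, and the bulky ligand favours the dearomative path as in the precedent. O-Alkenylation is excluded because O7 cannot be reached from C5, and only the Z bromide can close.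

Step 13
Reactants: 17 15-(tert-butyldimethylsilyloxy)labda-1,5,8,13(Z)-tetraen-7-one
Product: 18 15-(tert-butyldimethylsilyloxy)labda-5,8,13(Z)-trien-7-one
Conditions: H2 (1 atm), RhCl(PPh3)3 (5 mol %), benzene–EtOH (1:1), rt
Reagents that add atoms: none
Why: Homogeneous hydrogenation with RhCl(PPh3)3 should reduce only the cis-disubstituted C1=C2 bond and leave the trisubstituted side-chain alkene and the hindered dienone double bonds alone, as in the selective saturation of the disubstituted double bond of steroidal 1,4-dien-3-ones.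

Step 14
Reactants: 18 15-(tert-butyldimethylsilyloxy)labda-5,8,13(Z)-trien-7-one
Product: 20 15-(tert-butyldimethylsilyloxy)labda-6,8,13(Z)-trien-7-yl trifluoromethanesulfonate (5α-H), via lithium dienolate 19 (not isolated)
Conditions: Li (2.5 equiv), t-BuOH (1.0 equiv), NH3(l)–THF, −78 °C; isoprene; NH3 evaporated; then PhNTf2 (2.0 equiv), THF, −78 °C to 0 °C
Reagents that add atoms: N-phenylbis(trifluoromethanesulfonimide), O=S(=O)(N(c1ccccc1)S(=O)(=O)C(F)(F)F)C(F)(F)F
Why: Dissolving-metal reduction of a cross-conjugated dienone saturates the less substituted double bond (C5=C6, not the tetrasubstituted C8=C9) because the less alkylated enolate results, protonation at C5 on the α face gives the more stable trans ring fusion (5α-H, anti to the C10 methyl), and the regiodefined lithium enolate is trapped on oxygen (reductive triflation).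

Step 15
Reactants: 20 15-(tert-butyldimethylsilyloxy)labda-6,8,13(Z)-trien-7-yl trifluoromethanesulfonate
Product: 21 tert-butyldimethyl{[labda-6,8,13(Z)-trien-15-yl]oxy}silane (5α-H)
Conditions: Pd(OAc)2 (5 mol %), PPh3 (10 mol %), HCO2H (2 equiv), Bu3N (3 equiv), DMF, 60 °C
Reagents that add atoms: none
Why: Palladium-catalysed formate reduction of an enol triflate replaces OTf by H without moving the double bonds and gives the homoannular 6,8-diene, while the silyl ether and the isolated alkene do not react with zerovalent palladium.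

Step 16
Reactants: 21 tert-butyldimethyl{[labda-6,8,13(Z)-trien-15-yl]oxy}silane
Product: 23 15-(tert-butyldimethylsilyloxy)-9α-hydroxylabda-7,13(Z)-dien-6-one, via 6α,9α-endoperoxide 22 (not isolated)
Conditions: O2, tetraphenylporphyrin (1 mol %), visible light, CH2Cl2, −78 °C; then Et3N (2 equiv), 0 °C to rt
Reagents that add atoms: dioxygen, O=O
Why: Singlet oxygen adds [4+2] to the s-cis diene from the α face, away from the axial C10 and C4β methyl groups as with steroidal 5,7-dienes, which sets the 9α C–O bond, and the Kornblum–DeLaMare fragmentation removes the only proton on a peroxide carbon (H6) to give the 6-ketone and the 9α-alcohol.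

Step 17
Reactants: 23 15-(tert-butyldimethylsilyloxy)-9α-hydroxylabda-7,13(Z)-dien-6-one
Product: 24 15-(tert-butyldimethylsilyloxy)labda-7,13(Z)-diene-6β,9α-diol
Conditions: NaBH4 (1.5 equiv), CeCl3·7H2O (1.2 equiv), MeOH, −78 °C to −20 °C
Reagents that add atoms: none
Why: Luche 1,2-reduction of the enone should deliver hydride from the α face, because the β face of C6 is screened by the two syn-axial methyl groups on C4 and C10, so the 6β-alcohol results.

Step 18
Reactants: 24 15-(tert-butyldimethylsilyloxy)labda-7,13(Z)-diene-6β,9α-diol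
Product: 25 6β-acetoxy-15-(tert-butyldimethylsilyloxy)labda-7,13(Z)-dien-9α-ol
Conditions: Ac2O (5 equiv), DMAP (0.5 equiv), pyridine, 40 °C
Reagents that add atoms: acetic anhydride, CC(=O)OC(C)=O
Why: DMAP-catalysed acylation esterifies the secondary allylic 6β-hydroxyl, while the tertiary 9α-hydroxyl next to quaternary C10 is inert under these conditions.

Step 19
Reactants: 25 6β-acetoxy-15-(tert-butyldimethylsilyloxy)labda-7,13(Z)-dien-9α-ol
Product: 26 6β-acetoxy-15-(tert-butyldimethylsilyloxy)labda-8,13(Z)-dien-7α-ol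
Conditions: Ph3SiOReO3 (5 mol %), Et2O, 0 °C to rt
Reagents that add atoms: none
Why: Oxorhenium-catalysed 1,3-transposition of a tertiary allylic alcohol runs through a perrhenate ester and a cyclic [3,3] shift that is necessarily suprafacial on a cyclohexene, so the 9α oxygen arrives on the α face of C7 (trans to the 6β-acetate), driven by the tetrasubstituted C8=C9 bond and relief of strain at C9.

Step 20
Reactants: 26 6β-acetoxy-15-(tert-butyldimethylsilyloxy)labda-8,13(Z)-dien-7α-ol
Product: 27 (5S,6S,7S,10S)-6β-acetoxylabda-8,13(Z)-diene-7α,15-diol (CNP0183298.2)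
Conditions: HF·pyridine, pyridine, THF, 0 °C to rt
Reagents that add atoms: none
Why: Buffered fluoride cleaves the primary silyl ether, and the trans-diaxial 6β-acetate/7α-hydroxyl pair cannot form the cyclic orthoester needed for acyl migration, so the acetate should stay on O6.

**Compound list**

1 | 2-bromo-1,3-dimethylbenzene | Cc1cccc(C)c1Br | starting material
2 | 1-(3-bromo-2,4-dimethylphenyl)ethan-1-one | CC(=O)c1ccc(C)c(Br)c1C | intermediate
3 | 2-(3-bromo-2,4-dimethylphenyl)propan-2-ol | CC(C)(O)c1ccc(C)c(Br)c1C | intermediate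
4 | methyl 3-(3-bromo-2,4-dimethylphenyl)-3-methylbutanoate | COC(=O)CC(C)(C)c1ccc(C)c(Br)c1C | intermediate
5 | methyl 3-(3-bromo-5-iodo-2,4-dimethylphenyl)-3-methylbutanoate | COC(=O)CC(C)(C)c1cc(I)c(C)c(Br)c1C | intermediate
6 | methyl 3-[3-bromo-2,4-dimethyl-5-(4,4,5,5-tetramethyl-1,3,2-dioxaborolan-2-yl)phenyl]-3-methylbutanoate | COC(=O)CC(C)(C)c1cc(B2OC(C)(C)C(C)(C)O2)c(C)c(Br)c1C | intermediate (not isolated)
7 | methyl 3-(3-bromo-5-hydroxy-2,4-dimethylphenyl)-3-methylbutanoate | COC(=O)CC(C)(C)c1cc(O)c(C)c(Br)c1C | intermediate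
8 | methyl 3-(3-ethenyl-5-hydroxy-2,4-dimethylphenyl)-3-methylbutanoate | COC(=O)CC(C)(C)c1cc(O)c(C)c(C=C)c1C | intermediate
9 | but-2-yn-1-ol | CC#CCO | starting material
10 | sodium 2,2-bis(2-methoxyethoxy)-3-methyl-2,5-dihydro-1,2-oxaaluminol-2-uide | CC1=CCO[Al-]1(OCCOC)OCCOC.[Na+] | intermediate (not isolated)
11 | (Z)-3-iodobut-2-en-1-ol | C/C(I)=C/CO | intermediate
12 | tert-butyl{[(Z)-3-iodobut-2-en-1-yl]oxy}dimethylsilane | C/C(I)=C/CO[Si](C)(C)C(C)(C)C | intermediate
13 | methyl 3-{3-[2-(9-borabicyclo[3.3.1]nonan-9-yl)ethyl]-5-(9-borabicyclo[3.3.1]nonan-9-yloxy)-2,4-dimethylphenyl}-3-methylbutanoate | COC(=O)CC(C)(C)c1cc(OB2C3CCCC2CCC3)c(C)c(CCB2C3CCCC2CCC3)c1C | intermediate (not isolated)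
14 | methyl 3-{3-[(Z)-5-(tert-butyldimethylsilyloxy)-3-methylpent-3-en-1-yl]-5-hydroxy-2,4-dimethylphenyl}-3-methylbutanoate | COC(=O)CC(C)(C)c1cc(O)c(C)c(CC/C(C)=C\CO[Si](C)(C)C(C)(C)C)c1C | intermediate
15 | 3-{3-[(Z)-5-(tert-butyldimethylsilyloxy)-3-methylpent-3-en-1-yl]-5-hydroxy-2,4-dimethylphenyl}-3-methylbutanal | O=CCC(C)(C)c1cc(O)c(C)c(CC/C(C)=C\CO[Si](C)(C)C(C)(C)C)c1C | intermediate
16 | 5-[(Z)-5-bromo-2-methylpent-4-en-2-yl]-3-[(Z)-5-(tert-butyldimethylsilyloxy)-3-methylpent-3-en-1-yl]-2,4-dimethylphenol | Cc1c(O)cc(C(C)(C)C/C=C\Br)c(C)c1CC/C(C)=C\CO[Si](C)(C)C(C)(C)C | intermediate (key-step precursor)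
17 | 15-(tert-butyldimethylsilyloxy)labda-1,5,8,13(Z)-tetraen-7-one, 10β-methyl | O=C1C=C2C(C)(C)CC=C[C@]2(C)C(CC/C(C)=C\CO[Si](C)(C)C(C)(C)C)=C1C | intermediate (key-step product)
18 | 15-(tert-butyldimethylsilyloxy)labda-5,8,13(Z)-trien-7-one | O=C1C=C2C(C)(C)CCC[C@]2(C)C(CC/C(C)=C\CO[Si](C)(C)C(C)(C)C)=C1C | intermediate
19 | lithium 15-(tert-butyldimethylsilyloxy)labda-6,8,13(Z)-trien-7-olate, 5α-H | C1=C([O-])C(C)=C(CC/C(C)=C\CO[Si](C)(C)C(C)(C)C)[C@@]2(C)CCCC(C)(C)[C@H]12.[Li+] | intermediate (not isolated)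
20 | 15-(tert-butyldimethylsilyloxy)labda-6,8,13(Z)-trien-7-yl trifluoromethanesulfonate, 5α-H | C1=C(OS(=O)(=O)C(F)(F)F)C(C)=C(CC/C(C)=C\CO[Si](C)(C)C(C)(C)C)[C@@]2(C)CCCC(C)(C)[C@H]12 | intermediate
21 | tert-butyldimethyl{[labda-6,8,13(Z)-trien-15-yl]oxy}silane, 5α-H | C1=CC(C)=C(CC/C(C)=C\CO[Si](C)(C)C(C)(C)C)[C@@]2(C)CCCC(C)(C)[C@H]12 | intermediate
22 | 15-(tert-butyldimethylsilyloxy)-6α,9α-epidioxylabda-7,13(Z)-diene | [C@H]1(OO3)C=C(C)[C@]3(CC/C(C)=C\CO[Si](C)(C)C(C)(C)C)[C@@]2(C)CCCC(C)(C)[C@H]12 | intermediate (not isolated)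
23 | 15-(tert-butyldimethylsilyloxy)-9α-hydroxylabda-7,13(Z)-dien-6-one | O=C1C=C(C)[C@](O)(CC/C(C)=C\CO[Si](C)(C)C(C)(C)C)[C@@]2(C)CCCC(C)(C)[C@H]12 | intermediate
24 | 15-(tert-butyldimethylsilyloxy)labda-7,13(Z)-diene-6β,9α-diol | O[C@@H]1C=C(C)[C@](O)(CC/C(C)=C\CO[Si](C)(C)C(C)(C)C)[C@@]2(C)CCCC(C)(C)[C@H]12 | intermediate
25 | 6β-acetoxy-15-(tert-butyldimethylsilyloxy)labda-7,13(Z)-dien-9α-ol | CC(=O)O[C@@H]1C=C(C)[C@](O)(CC/C(C)=C\CO[Si](C)(C)C(C)(C)C)[C@@]2(C)CCCC(C)(C)[C@H]12 | intermediate
26 | 6β-acetoxy-15-(tert-butyldimethylsilyloxy)labda-8,13(Z)-dien-7α-ol | CC(=O)O[C@@H]1[C@@H](O)C(C)=C(CC/C(C)=C\CO[Si](C)(C)C(C)(C)C)[C@@]2(C)CCCC(C)(C)[C@H]12 | intermediate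
27 | (5S,6S,7S,10S)-6β-acetoxylabda-8,13(Z)-diene-7α,15-diol | CC(=O)O[C@@H]1[C@@H](O)C(C)=C(CC/C(C)=C\CO)[C@@]2(C)CCCC(C)(C)[C@H]12 | target

**Count and risks**

Total: 20 steps. Longest linear sequence: 18 steps (steps 1–6 and 9–20 from compound 1); the side-chain iodide 12 takes 2 steps from compound 9.

Most likely to fail:

1. Step 12. The alkenyl bromide may be reduced instead of cyclising, the chain may close at the ortho carbon with re-aromatisation, or the enantioselectivity may be low. The fallback sets out from aldehyde 15 and returns at 18, so it also replaces step 13. Methylenation of 15 (Ph3PCH3Br, KOtBu, THF) gives 5-(2-methylpent-4-en-2-yl)-3-[(Z)-5-(tert-butyldimethylsilyloxy)-3-methylpent-3-en-1-yl]-2,4-dimethylphenol F1. Hydroboration of the terminal alkene only (9-BBN, then NaOH/H2O2) gives 5-(5-hydroxy-2-methylpentan-2-yl)-3-[(Z)-5-(tert-butyldimethylsilyloxy)-3-methylpent-3-en-1-yl]-2,4-dimethylphenol F2. Appel bromination (CBr4, PPh3), which leaves the phenol alone, gives 5-(5-bromo-2-methylpentan-2-yl)-3-[(Z)-5-(tert-butyldimethylsilyloxy)-3-methylpent-3-en-1-yl]-2,4-dimethylphenol F3. Intramolecular para-C-alkylation of the phenoxide (KOtBu, t-BuOH, high dilution, 70 °C; the classical phenoxide route to fused cyclohexadienones, with the same rotamer bias toward C10) gives racemic 15-(tert-butyldimethylsilyloxy)labda-5,8,13(Z)-trien-7-one F4. Preparative chromatography on a chiral stationary phase then delivers 18.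

2. Step 14. Protonation of the reduced dienone may go to C9 instead of C5, and the allylic silyl ether may suffer reductive cleavage. The fallback sets out from 18 and returns at 20; it takes the tetrasubstituted double bond out of conjugation before the reduction. γ-Deprotonation at C11 (LiN(i-Pr)2, THF–HMPA, −78 °C) and kinetic α-protonation with AcOH give 15-(tert-butyldimethylsilyloxy)labda-5,9(11),13(Z)-trien-7-one F5. This simple enone is reduced without ambiguity (Li, NH3, t-BuOH, then NH4Cl) to 15-(tert-butyldimethylsilyloxy)labda-9(11),13(Z)-dien-7-one F6 (5α-H). Base (DBU, CH2Cl2) moves the double bond back into conjugation to give 15-(tert-butyldimethylsilyloxy)labda-8,13(Z)-dien-7-one F7. Kinetic deprotonation at C6 (LiN(i-Pr)2, −78 °C) and PhNTf2 give 20.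

3. Step 19. The tertiary alcohol may dehydrate, or ionisation next to the 6β-acetate may erode the facial fidelity of the oxygen shift. The fallback sets out from 25 and returns at 26. Oxidative transposition with pyridinium chlorochromate [C5H5NH][CrO3Cl] (Babler–Dauben) gives 6β-acetoxy-15-(tert-butyldimethylsilyloxy)labda-8,13(Z)-dien-7-one F8. Luche reduction, anti to the axial acetate, gives 6β-acetoxy-15-(tert-butyldimethylsilyloxy)labda-8,13(Z)-dien-7β-ol F9. Mitsunobu inversion with formic acid (PPh3, diisopropyl azodicarboxylate) gives 6β-acetoxy-15-(tert-butyldimethylsilyloxy)-7α-formyloxylabda-8,13(Z)-diene F10. Selective methanolysis of the formate (KHCO3, MeOH, 0 °C) leaves the acetate and gives 26.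

**Further compounds**

F1 | step 12 | 5-(2-methylpent-4-en-2-yl)-3-[(Z)-5-(tert-butyldimethylsilyloxy)-3-methylpent-3-en-1-yl]-2,4-dimethylphenol | C=CCC(C)(C)c1cc(O)c(C)c(CC/C(C)=C\CO[Si](C)(C)C(C)(C)C)c1C
F2 | step 12 | 5-(5-hydroxy-2-methylpentan-2-yl)-3-[(Z)-5-(tert-butyldimethylsilyloxy)-3-methylpent-3-en-1-yl]-2,4-dimethylphenol | OCCCC(C)(C)c1cc(O)c(C)c(CC/C(C)=C\CO[Si](C)(C)C(C)(C)C)c1C
F3 | step 12 | 5-(5-bromo-2-methylpentan-2-yl)-3-[(Z)-5-(tert-butyldimethylsilyloxy)-3-methylpent-3-en-1-yl]-2,4-dimethylphenol | BrCCCC(C)(C)c1cc(O)c(C)c(CC/C(C)=C\CO[Si](C)(C)C(C)(C)C)c1C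
F4 | step 12 | racemic 15-(tert-butyldimethylsilyloxy)labda-5,8,13(Z)-trien-7-one | O=C1C=C2C(C)(C)CCCC2(C)C(CC/C(C)=C\CO[Si](C)(C)C(C)(C)C)=C1C
F5 | step 14 | 15-(tert-butyldimethylsilyloxy)labda-5,9(11),13(Z)-trien-7-one (mixture at C8 and C9=C11) | O=C1C=C2C(C)(C)CCC[C@]2(C)C(=CC/C(C)=C\CO[Si](C)(C)C(C)(C)C)C1C
F6 | step 14 | 15-(tert-butyldimethylsilyloxy)labda-9(11),13(Z)-dien-7-one, 5α-H | C1C(=O)C(C)C(=CC/C(C)=C\CO[Si](C)(C)C(C)(C)C)[C@@]2(C)CCCC(C)(C)[C@H]12
F7 | step 14 | 15-(tert-butyldimethylsilyloxy)labda-8,13(Z)-dien-7-one, 5α-H | C1C(=O)C(C)=C(CC/C(C)=C\CO[Si](C)(C)C(C)(C)C)[C@@]2(C)CCCC(C)(C)[C@H]12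
F8 | step 19 | 6β-acetoxy-15-(tert-butyldimethylsilyloxy)labda-8,13(Z)-dien-7-one | CC(=O)O[C@@H]1C(=O)C(C)=C(CC/C(C)=C\CO[Si](C)(C)C(C)(C)C)[C@@]2(C)CCCC(C)(C)[C@H]12
F9 | step 19 | 6β-acetoxy-15-(tert-butyldimethylsilyloxy)labda-8,13(Z)-dien-7β-ol | CC(=O)O[C@@H]1[C@H](O)C(C)=C(CC/C(C)=C\CO[Si](C)(C)C(C)(C)C)[C@@]2(C)CCCC(C)(C)[C@H]12
F10 | step 19 | 6β-acetoxy-15-(tert-butyldimethylsilyloxy)-7α-formyloxylabda-8,13(Z)-diene | CC(=O)O[C@@H]1[C@@H](OC=O)C(C)=C(CC/C(C)=C\CO[Si](C)(C)C(C)(C)C)[C@@]2(C)CCCC(C)(C)[C@H]12
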